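(All runs are simulated from invented constants, and the scatter is random.)

The easy step was south, which stayed at 20 °C throughout, so I took that flask as the zero of my scale: there a minute counts as one minute.

| flask | substrate | temperature | remark | time |
|---|---|---|---|---|
| Tuesday's | 0.050 M | 15 °C | run made earlier |  |
| Friday's | 0.075 M | 35 °C | run made earlier |  |
| north-east | 0.10 M |  | at 50 °C until 80 s, from then on at 20 °C | 6.0 min |
| south | 0.10 M |  | at 20 °C throughout | 6.0 min |

But north-east spent 80 s at 50 °C, so I needed the worth of a hot minute, and the earlier runs had to give it.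

| run | time / min | ring / % |
|---|---|---|
| Tuesday's | 3.00 | 9.3 |
| Tuesday's | 8.00 | 23.7 |
| Tuesday's | 15.0 | 32.4 |
| Tuesday's | 50.0 | 68.6 |
| Friday's | 2.00 | 52.1 |
| Friday's | 5.00 | 71.7 |
| Friday's | 10.0 | 66.3 |
| Friday's | 15.0 | 62.2 |

(each reading ± 1 percentage point)

I took the highest reading of Friday's run, 71.7%, as the ceiling of ring, and read a first-order rate constant k from the first reading of each run: 0.0463 min⁻¹ at 15 °C and 0.648 min⁻¹ at 35 °C. These gave an activation energy of 97.4 kJ mol⁻¹, so k at 50 °C stood f = 40.9 times its value at 20 °C, and I counted each minute at 50 °C as f minutes. North-east therefore came to 59.2 min; this dose D is the minutes at 20 °C that equal a flask's whole heating.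

By the same reckoning k in Friday's run stood 7.00 times its value at 20 °C, so north-east's D lay between that run's readings at 5.00 min and 10.0 min, and I expected 66.3% to 71.7%. South's 6.0 min matched 12.0 min of Tuesday's run, so I expected 23.7% to 32.4% there.

- the flask that ends with the higher amount of ring, in percent of the substrate charged, or "neither" when 2 percentage points or less lies between them (north-east / south / neither)
- final ring, as a percentage of the substrate charged, in north-east
- final ring, as a percentage of the substrate charged, in south

- a reading or a percentage of ring counts all its forms, free or not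

The forecast chose north-east, with 63% (48% to 74%) and 23% (13% to 35%), holding that “80 s at 50 °C should nearly finish conversion”, and its north-east figure stood lower than my span.

North-east ended at 71.4% and south at 24.1%, so north-east held more ring.

    substrate ⇌ dormant form (K = 1.40, k = 0.00508 s⁻¹, Ea = 80.0 kJ mol⁻¹, ΔH = −44.0 kJ mol⁻¹)
    crystals ⇌ ring, rate k2*(cs2 - [ring]) while solid is left; crystals form when [ring] > cs2 (solubility = 0.0710 M, k = 5.44 s⁻¹)
    substrate → ring (k = 0.0838 s⁻¹, Ea = 95.0 kJ mol⁻¹)
    ring ⇌ isomer of the product (K = 1.04, k = 0.00663 s⁻¹, Ea = 88.0 kJ mol⁻¹, ΔH = 38.0 kJ mol⁻¹)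
    2 substrate ⇌ open dimer (K = 13.8 M⁻¹, k = 2.54 M⁻¹ s⁻¹, Ea = 56.0 kJ mol⁻¹, ΔH = −22.0 kJ mol⁻¹)
    (constants at 50 °C)

Neither flask had come to rest. South, left until 60.0 min, had a dose close to north-east's 59.2 min and stood at 74.5%, a gain of 50 percentage points. North-east, left until 60.0 min, gained 6.7 points and reached 78.1% with its crystals counted in, and those crystals stood at 7.05% of the substrate charged.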